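**Retrosynthetic overview**
- The target is cut back at the C6 veratroate and the C2/C10 acetates; the C6 carbinol comes from a C6 ketone by C4‑hydroxyl‑directed reduction, and the C8 methyl from an ester.
- Feature used: ring A (seven‑membered, C1–C10–C9=C8–C7–C6–C5) is a cyclohepta‑1,4‑diene once the C6 oxygen is written as a C5=C6 enol silyl ether. Its only sp3–sp3 bond, C1(quaternary, Me)–C10(carbinol), is the bond formed in a divinylcyclopropane [3,3] shift.
- Key disconnection, a formal (4+3): bonds C7–C8 and C1–C10, from 2‑silyloxydiene 13 (ring B cyclopentene) and the (E)‑4‑silyloxy vinyldiazoacetate 17.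
- Ring B comes first, from (R)‑4‑silyloxycyclopentenone: C4 is set by isopropyl addition anti to the C2 oxygen, and C2 is then inverted by Mitsunobu to give the trans C2‑O/C4‑O pattern. Ring A is closed second, in the key step.
- C5 (trans ring fusion) and C6 are set after the key step.

Key step: step 13

Remark: atoms are numbered as above (ring B: C1–C5; ring A: C1, C10, C9, C8, C7, C6, C5) and bicyclic names use this numbering; β is the face of the C1 methyl group; TBS = tert‑butyldimethylsilyl, TES = triethylsilyl; an enol silyl ether replaces an ethyl enol ether at C6 because aqueous acid would ionise the C4 oxygen that is allylic to the enol ether.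

**Step 1**
Reactants: 1 (R)-4-(TBSO)cyclopent-2-en-1-one
Product: 2 (3R,4R)-4-(TBSO)-3-methyl-1-(trimethylsilyloxy)cyclopent-1-ene
Conditions: MeMgBr, CuBr·SMe2 (cat.), TMSCl, THF, −78 °C
Reagents that add atoms: methylmagnesium bromide, C[Mg]Br; chlorotrimethylsilane, C[Si](C)(C)Cl
Why: Copper‑catalysed conjugate addition delivers methyl anti to the silyloxy group, and TMSCl traps the enolate regiospecifically before the silyloxy group can be eliminated (conjugate addition with enolate trapping).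

**Step 2**
Reactants: 2 (3R,4R)-4-(TBSO)-3-methyl-1-(trimethylsilyloxy)cyclopent-1-ene
Product: 3 (R)-4-(TBSO)-3-methylcyclopent-2-en-1-one
Conditions: Pd(OAc)2 (10 mol %), O2 (1 atm), DMSO, rt
Reagents that add atoms: none
Why: Saegusa–Ito oxidation of the regiodefined silyl enol ether restores the enone toward the methyl‑bearing carbon, erasing that stereocentre and leaving the silyloxy carbon untouched.

**Step 3**
Reactants: 3 (R)-4-(TBSO)-3-methylcyclopent-2-en-1-one
Product: 4 (R)-4-(TBSO)-2-iodo-3-methylcyclopent-2-en-1-one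
Conditions: I2, pyridine, CH2Cl2, 0 °C to rt
Reagents that add atoms: iodine, II
Why: Pyridine‑mediated α‑iodination of the enone (addition, iodination, elimination) installs the handle for the later cross‑coupling.

**Step 4**
Reactants: 4 (R)-4-(TBSO)-2-iodo-3-methylcyclopent-2-en-1-one
Product: 5 (1R,4R)-4-(TBSO)-2-iodo-3-methyl-1-(propan-2-yl)cyclopent-2-en-1-ol
Conditions: i-PrMgCl, CeCl3, THF, −78 °C
Reagents that add atoms: isopropylmagnesium chloride, CC(C)[Mg]Cl
Why: The cerium‑modified Grignard reagent adds 1,2 to the hindered iodoenone without iodine–magnesium exchange and from the face anti to the silyloxy group, which fixes the tertiary carbinol (C4) with its hydroxyl cis to the C2 oxygen.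

**Step 5**
Reactants: 5 (1R,4R)-4-(TBSO)-2-iodo-3-methyl-1-(propan-2-yl)cyclopent-2-en-1-ol
Product: 6 (1R,4R)-2-iodo-3-methyl-1-(propan-2-yl)cyclopent-2-ene-1,4-diol
Conditions: Bu4NF, THF, 0 °C
Reagents that add atoms: none
Why: Fluoride desilylation frees the secondary allylic alcohol for inversion.

**Step 6**
Reactants: 6 (1R,4R)-2-iodo-3-methyl-1-(propan-2-yl)cyclopent-2-ene-1,4-diol
Product: 7 (1S,4R)-4-hydroxy-3-iodo-2-methyl-4-(propan-2-yl)cyclopent-2-en-1-yl 4-nitrobenzoate
Conditions: 4-nitrobenzoic acid, PPh3, diisopropyl azodicarboxylate, THF, 0 °C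
Reagents that add atoms: 4-nitrobenzoic acid, O=C(O)c1ccc(cc1)[N+](=O)[O-]
Why: Mitsunobu esterification inverts the secondary allylic carbinol by SN2 and so turns the cis relationship from step 4 into the trans C2‑O/C4‑O relationship of the target; the tertiary alcohol does not react.

**Step 7**
Reactants: 7 (1S,4R)-4-hydroxy-3-iodo-2-methyl-4-(propan-2-yl)cyclopent-2-en-1-yl 4-nitrobenzoate
Product: 8 (1R,4S)-2-iodo-3-methyl-1-(propan-2-yl)cyclopent-2-ene-1,4-diol
Conditions: K2CO3 (cat.), MeOH, 0 °C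
Reagents that add atoms: none
Why: Mild transesterification removes the nitrobenzoate without touching the vinyl iodide.

**Step 8**
Reactants: 8 (1R,4S)-2-iodo-3-methyl-1-(propan-2-yl)cyclopent-2-ene-1,4-diol
Product: 9 (1R,4S)-4-(TBSO)-2-iodo-3-methyl-1-(propan-2-yl)cyclopent-2-en-1-ol
Conditions: TBSCl, imidazole, DMF, rt
Reagents that add atoms: tert-butylchlorodimethylsilane, CC(C)(C)[Si](C)(C)Cl
Why: The secondary alcohol is silylated selectively over the hindered tertiary one (silyl protection).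

**Step 9**
Reactants: 9 (1R,4S)-4-(TBSO)-2-iodo-3-methyl-1-(propan-2-yl)cyclopent-2-en-1-ol; 10 tributyl(1-ethoxyethenyl)stannane
Product: 12 1-[(3S,5R)-3-(TBSO)-5-hydroxy-2-methyl-5-(propan-2-yl)cyclopent-1-en-1-yl]ethan-1-one, via ethoxyvinyl diene 11 (not isolated)
Conditions: Pd(PPh3)4 (5 mol %), CuI (10 mol %), CsF, DMF, 45 °C; then 1 M HCl, THF, 0 °C
Reagents that add atoms: water, O
Why: Stille coupling under copper/fluoride activation (suited to hindered vinyl iodides) gives the 2‑ethoxydiene, whose terminal enol ether is hydrolysed on acidic work‑up, so that the stannane acts as an acetyl anion equivalent.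

**Step 10**
Reactants: 12 1-[(3S,5R)-3-(TBSO)-5-hydroxy-2-methyl-5-(propan-2-yl)cyclopent-1-en-1-yl]ethan-1-one
Product: 13 (3S,5R)-3-(TBSO)-2-methyl-5-(propan-2-yl)-5-(TESO)-1-[1-(TESO)ethenyl]cyclopent-1-ene
Conditions: TESOTf (2.5 equiv), Et3N, CH2Cl2, −78 to 0 °C
Reagents that add atoms: triethylsilyl trifluoromethanesulfonate, CC[Si](CC)(CC)OS(=O)(=O)C(F)(F)F
Why: Silyl triflate and amine silylate the tertiary alcohol and convert the methyl ketone, by deprotonation at the methyl group, into the 2‑silyloxydiene in one operation (silyl enol ether formation).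

**Step 11**
Reactants: 14 ethyl diazoacetate; 15 (TBSO)acetaldehyde
Product: 16 ethyl 4-(TBSO)-2-diazo-3-hydroxybutanoate (racemic)
Conditions: DBU (10 mol %), MeCN, rt
Reagents that add atoms: none
Why: Base‑catalysed aldol‑type addition of the diazoacetate carbon to the aldehyde gives the β‑hydroxy‑α‑diazo ester.

**Step 12**
Reactants: 16 ethyl 4-(TBSO)-2-diazo-3-hydroxybutanoate
Product: 17 ethyl (E)-4-(TBSO)-2-diazobut-3-enoate
Conditions: POCl3, Et3N, CH2Cl2, 0 °C
Reagents that add atoms: none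
Why: Dehydration through the dichlorophosphate (anti elimination with the two large groups apart) should give the (E)‑silyloxyvinyl diazoacetate, the geometry that later places the C10 oxygen.

**Step 13**
Reactants: 13 (3S,5R)-3-(TBSO)-2-methyl-5-(propan-2-yl)-5-(TESO)-1-[1-(TESO)ethenyl]cyclopent-1-ene; 17 ethyl (E)-4-(TBSO)-2-diazobut-3-enoate
Product: 19 ethyl 2α,10α-bis(TBSO)-4β,6-bis(TESO)-1β-methyl-4α-(propan-2-yl)bicyclo[5.3.0]deca-5,8-diene-8-carboxylate, via cis-divinylcyclopropane 18 (not isolated)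
Conditions: Rh2(S-DOSP)4 [dirhodium tetrakis((S)-N-(4-dodecylphenylsulfonyl)prolinate)] (1 mol %), hexanes, −40 °C, slow addition of 17; then rt to 60 °C
Reagents that add atoms: none
Why: Proposed new method: the carbenoid formed from 17 at divalent rhodium (donor silyloxyvinyl, acceptor ester) should cyclopropanate the electron‑rich, unhindered 1‑silyloxyvinyl alkene of 13 (bonds C8–C7 and C8–C6) and spare the tetrasubstituted ring alkene, and the cis‑divinylcyclopropane 18 should then undergo a [3,3] shift through a boat transition state that forms C1–C10 and breaks C6–C8. The closest known reaction type is the dirhodium‑catalysed cyclopropanation of 1‑vinylcycloalkenes and 2‑oxygenated dienes by vinyldiazoacetates with in situ divinylcyclopropane rearrangement, which has not been shown with a 4‑silyloxy vinyldiazoacetate or with this doubly flanked diene terminus. Ring A is closed by this sigmatropic ring expansion (formal (4+3) annulation) and not by an ionic cyclisation. C1 and C10 are created together: the face of the enol ether attacked by the carbenoid fixes the cyclopropane configuration and thereby the face of C1 reached by C10, and that face is chosen by the chiral catalyst; the S‑prolinate is picked by transposing the sense of induction known for monosubstituted alkenes, and the antipodal catalyst is the remedy should the C2/C4 substituents oppose it. The relative configuration follows from the boat geometry, where the two E substituents (silyloxy on C10, ring carbon C2 on C1) end up cis, so the C10 oxygen is trans to the C1 methyl group. The step needs cyclopropanation to win over vinylogous attack at the silyloxy‑bearing terminus and over silyl transfer, which the E substituent, the non‑polar solvent and the hindered catalyst should favour, and it needs the Z methyl group on C1 to be tolerated in the Cope step, for which the s‑cis‑capable enol ether and gentle heating are provided.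

**Step 14**
Reactants: 19 ethyl 2α,10α-bis(TBSO)-4β,6-bis(TESO)-1β-methyl-4α-(propan-2-yl)bicyclo[5.3.0]deca-5,8-diene-8-carboxylate
Product: 20 [2α,10α-bis(TBSO)-4β,6-bis(TESO)-1β-methyl-4α-(propan-2-yl)bicyclo[5.3.0]deca-5,8-dien-8-yl]methanol
Conditions: i-Bu2AlH, CH2Cl2, −78 °C; Rochelle salt work-up
Reagents that add atoms: none
Why: The unsaturated ester is reduced 1,2 to the allylic alcohol while silyl ethers and the enol silyl ether stay intact (hydride reduction).

**Step 15**
Reactants: 20 [2α,10α-bis(TBSO)-4β,6-bis(TESO)-1β-methyl-4α-(propan-2-yl)bicyclo[5.3.0]deca-5,8-dien-8-yl]methanol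
Product: 22 2α,10α-bis(TBSO)-4β,6-bis(TESO)-1β,8-dimethyl-4α-(propan-2-yl)bicyclo[5.3.0]deca-5,8-diene, via allylic mesylate 21 (not isolated)
Conditions: MsCl, Et3N, CH2Cl2, −30 °C; then LiBHEt3, THF, −30 to 0 °C
Reagents that add atoms: none
Why: The primary allylic mesylate is displaced by hydride in an SN2 reduction at the unhindered primary carbon (attack at C9 is disfavoured next to the C10 silyloxy group), which turns the ester carbon into the C8 methyl group.

**Step 16**
Reactants: 22 2α,10α-bis(TBSO)-4β,6-bis(TESO)-1β,8-dimethyl-4α-(propan-2-yl)bicyclo[5.3.0]deca-5,8-diene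
Product: 23 2α,10α-bis(TBSO)-4β-hydroxy-1β,8-dimethyl-4α-(propan-2-yl)-5β-H-bicyclo[5.3.0]dec-8-en-6-one (cis-fused)
Conditions: HF·pyridine, excess pyridine, THF, 0 °C
Reagents that add atoms: none
Why: Buffered fluoride cleaves the enol silyl ether and the tertiary TES ether while the two secondary TBS ethers survive; C‑protonation at C5 is expected on the more open β face, so the cis‑fused ketone should predominate (any trans‑fused 24 formed is carried on).

**Step 17**
Reactants: 23 2α,10α-bis(TBSO)-4β-hydroxy-1β,8-dimethyl-4α-(propan-2-yl)-5β-H-bicyclo[5.3.0]dec-8-en-6-one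
Product: 24 2α,10α-bis(TBSO)-4β-hydroxy-1β,8-dimethyl-4α-(propan-2-yl)-5α-H-bicyclo[5.3.0]dec-8-en-6-one (trans-fused)
Conditions: DBU (0.3 equiv), PhMe, rt, stopped at equilibrium
Reagents that add atoms: none
Why: Base‑mediated epimerisation α to the ketone should move C5 to the trans‑fused isomer, in which C6 is anti to the C4 isopropyl group and the C4 hydroxyl can hydrogen‑bond to the C6 carbonyl.

**Step 18**
Reactants: 24 2α,10α-bis(TBSO)-4β-hydroxy-1β,8-dimethyl-4α-(propan-2-yl)-5α-H-bicyclo[5.3.0]dec-8-en-6-one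
Product: 25 2α,10α-bis(TBSO)-1β,8-dimethyl-4α-(propan-2-yl)-5α-H-bicyclo[5.3.0]dec-8-ene-4β,6α-diol
Conditions: Me4NBH(OAc)3, AcOH–MeCN, −30 °C to rt
Reagents that add atoms: none
Why: Evans–Saksena reduction: the C4 alkoxyborohydride delivers hydride intramolecularly to the β face of C6, giving the 6α‑alcohol; only the trans‑fused ketone has the C4 oxygen and C6 on the same face, so residual 23 is not reduced.

**Step 19**
Reactants: 25 2α,10α-bis(TBSO)-1β,8-dimethyl-4α-(propan-2-yl)-5α-H-bicyclo[5.3.0]dec-8-ene-4β,6α-diol; 26 3,4-dimethoxybenzoyl chloride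
Product: 27 2α,10α-bis(TBSO)-4β-hydroxy-1β,8-dimethyl-4α-(propan-2-yl)-5α-H-bicyclo[5.3.0]dec-8-en-6α-yl 3,4-dimethoxybenzoate
Conditions: DMAP (cat.), Et3N, CH2Cl2, rt to 40 °C
Reagents that add atoms: none
Why: DMAP‑catalysed acylation esterifies the secondary C6 hydroxyl; the tertiary C4 hydroxyl is too hindered to react.

**Step 20**
Reactants: 27 2α,10α-bis(TBSO)-4β-hydroxy-1β,8-dimethyl-4α-(propan-2-yl)-5α-H-bicyclo[5.3.0]dec-8-en-6α-yl 3,4-dimethoxybenzoate
Product: 28 2α,4β,10α-trihydroxy-1β,8-dimethyl-4α-(propan-2-yl)-5α-H-bicyclo[5.3.0]dec-8-en-6α-yl 3,4-dimethoxybenzoate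
Conditions: Bu4NF, AcOH, THF, rt to 40 °C
Reagents that add atoms: none
Why: Acetic‑acid‑buffered fluoride removes both hindered TBS ethers without acyl migration or ester cleavage (desilylation).

**Step 21**
Reactants: 28 2α,4β,10α-trihydroxy-1β,8-dimethyl-4α-(propan-2-yl)-5α-H-bicyclo[5.3.0]dec-8-en-6α-yl 3,4-dimethoxybenzoate
Product: 29 CNP0320758.1, 2α,10α-diacetoxy-4β-hydroxy-1β,8-dimethyl-4α-(propan-2-yl)-5α-H-bicyclo[5.3.0]dec-8-en-6α-yl 3,4-dimethoxybenzoate
Conditions: Ac2O, pyridine, DMAP (cat.), CH2Cl2, 0 °C to rt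
Reagents that add atoms: acetic anhydride, CC(=O)OC(C)=O
Why: Acetylation of the two secondary alcohols at C2 and C10 completes the target; the tertiary C4 alcohol should stay free under these mild conditions.

**Compound list**
1 | (R)-4-(tert-butyldimethylsilyloxy)cyclopent-2-en-1-one | O=C1C=C[C@H](O[Si](C)(C)C(C)(C)C)C1 | starting material
2 | (3R,4R)-4-(TBSO)-3-methyl-1-(trimethylsilyloxy)cyclopent-1-ene | C[Si](C)(C)OC1=C[C@@H](C)[C@H](O[Si](C)(C)C(C)(C)C)C1 | intermediate
3 | (R)-4-(TBSO)-3-methylcyclopent-2-en-1-one | O=C1C=C(C)[C@H](O[Si](C)(C)C(C)(C)C)C1 | intermediate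
4 | (R)-4-(TBSO)-2-iodo-3-methylcyclopent-2-en-1-one | O=C1C(I)=C(C)[C@H](O[Si](C)(C)C(C)(C)C)C1 | intermediate
5 | (1R,4R)-4-(TBSO)-2-iodo-3-methyl-1-(propan-2-yl)cyclopent-2-en-1-ol | IC1=C(C)[C@H](O[Si](C)(C)C(C)(C)C)C[C@@]1(O)C(C)C | intermediate
6 | (1R,4R)-2-iodo-3-methyl-1-(propan-2-yl)cyclopent-2-ene-1,4-diol (cis) | IC1=C(C)[C@H](O)C[C@@]1(O)C(C)C | intermediate
7 | (1S,4R)-4-hydroxy-3-iodo-2-methyl-4-(propan-2-yl)cyclopent-2-en-1-yl 4-nitrobenzoate | IC1=C(C)[C@@H](OC(=O)c2ccc(cc2)[N+](=O)[O-])C[C@@]1(O)C(C)C | intermediate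
8 | (1R,4S)-2-iodo-3-methyl-1-(propan-2-yl)cyclopent-2-ene-1,4-diol (trans) | IC1=C(C)[C@@H](O)C[C@@]1(O)C(C)C | intermediate
9 | (1R,4S)-4-(TBSO)-2-iodo-3-methyl-1-(propan-2-yl)cyclopent-2-en-1-ol | IC1=C(C)[C@@H](O[Si](C)(C)C(C)(C)C)C[C@@]1(O)C(C)C | intermediate
10 | tributyl(1-ethoxyethenyl)stannane | CCCC[Sn](CCCC)(CCCC)C(=C)OCC | starting material
11 | (1R,4S)-4-(TBSO)-2-(1-ethoxyethenyl)-3-methyl-1-(propan-2-yl)cyclopent-2-en-1-ol | C=C(OCC)C1=C(C)[C@@H](O[Si](C)(C)C(C)(C)C)C[C@@]1(O)C(C)C | intermediate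
12 | 1-[(3S,5R)-3-(TBSO)-5-hydroxy-2-methyl-5-(propan-2-yl)cyclopent-1-en-1-yl]ethan-1-one | CC(=O)C1=C(C)[C@@H](O[Si](C)(C)C(C)(C)C)C[C@@]1(O)C(C)C | intermediate
13 | (3S,5R)-3-(TBSO)-2-methyl-5-(propan-2-yl)-5-(TESO)-1-[1-(TESO)ethenyl]cyclopent-1-ene (key-step precursor) | C=C(O[Si](CC)(CC)CC)C1=C(C)[C@@H](O[Si](C)(C)C(C)(C)C)C[C@@]1(O[Si](CC)(CC)CC)C(C)C | intermediate
14 | ethyl diazoacetate | CCOC(=O)C=[N+]=[N-] | starting material
15 | (tert-butyldimethylsilyloxy)acetaldehyde | O=CCO[Si](C)(C)C(C)(C)C | starting material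
16 | ethyl 4-(TBSO)-2-diazo-3-hydroxybutanoate (racemic) | CCOC(=O)C(=[N+]=[N-])C(O)CO[Si](C)(C)C(C)(C)C | intermediate
17 | ethyl (E)-4-(TBSO)-2-diazobut-3-enoate | CCOC(=O)C(=[N+]=[N-])/C=C/O[Si](C)(C)C(C)(C)C | intermediate
18 | cis-divinylcyclopropane: ethyl 1-[(E)-2-(TBSO)ethenyl]-2-(TESO)-2-(ring B cyclopentenyl)cyclopropane-1-carboxylate, alkenyl groups cis | CCOC(=O)[C@]1(/C=C/O[Si](C)(C)C(C)(C)C)C[C@@]1(O[Si](CC)(CC)CC)C2=C(C)[C@@H](O[Si](C)(C)C(C)(C)C)C[C@@]2(O[Si](CC)(CC)CC)C(C)C | intermediate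
19 | ethyl 2α,10α-bis(TBSO)-4β,6-bis(TESO)-1β-methyl-4α-(propan-2-yl)bicyclo[5.3.0]deca-5,8-diene-8-carboxylate (key-step product) | CC[Si](CC)(CC)OC1=C2[C@](O[Si](CC)(CC)CC)(C(C)C)C[C@H](O[Si](C)(C)C(C)(C)C)[C@]2(C)[C@H](O[Si](C)(C)C(C)(C)C)C=C(C(=O)OCC)C1 | intermediate
20 | corresponding C8 hydroxymethyl compound (allylic alcohol) | CC[Si](CC)(CC)OC1=C2[C@](O[Si](CC)(CC)CC)(C(C)C)C[C@H](O[Si](C)(C)C(C)(C)C)[C@]2(C)[C@H](O[Si](C)(C)C(C)(C)C)C=C(CO)C1 | intermediate
21 | corresponding allylic methanesulfonate | CC[Si](CC)(CC)OC1=C2[C@](O[Si](CC)(CC)CC)(C(C)C)C[C@H](O[Si](C)(C)C(C)(C)C)[C@]2(C)[C@H](O[Si](C)(C)C(C)(C)C)C=C(COS(C)(=O)=O)C1 | intermediate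
22 | 2α,10α-bis(TBSO)-4β,6-bis(TESO)-1β,8-dimethyl-4α-(propan-2-yl)bicyclo[5.3.0]deca-5,8-diene | CC[Si](CC)(CC)OC1=C2[C@](O[Si](CC)(CC)CC)(C(C)C)C[C@H](O[Si](C)(C)C(C)(C)C)[C@]2(C)[C@H](O[Si](C)(C)C(C)(C)C)C=C(C)C1 | intermediate
23 | cis-fused (5β-H) 4β-hydroxy-6-ketone | O=C1CC(C)=C[C@@H](O[Si](C)(C)C(C)(C)C)[C@@]2(C)[C@@H](O[Si](C)(C)C(C)(C)C)C[C@@](O)(C(C)C)[C@@H]12 | intermediate
24 | trans-fused (5α-H) 4β-hydroxy-6-ketone | O=C1CC(C)=C[C@@H](O[Si](C)(C)C(C)(C)C)[C@@]2(C)[C@@H](O[Si](C)(C)C(C)(C)C)C[C@@](O)(C(C)C)[C@H]12 | intermediate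
25 | 2α,10α-bis(TBSO) 4β,6α-diol | O[C@H]1CC(C)=C[C@@H](O[Si](C)(C)C(C)(C)C)[C@@]2(C)[C@@H](O[Si](C)(C)C(C)(C)C)C[C@@](O)(C(C)C)[C@H]12 | intermediate
26 | 3,4-dimethoxybenzoyl chloride | COc1ccc(cc1OC)C(Cl)=O | starting material
27 | 2α,10α-bis(TBSO) 4β-hydroxy 6α-(3,4-dimethoxybenzoate) | COc1ccc(C(=O)O[C@H]2CC(C)=C[C@@H](O[Si](C)(C)C(C)(C)C)[C@@]3(C)[C@@H](O[Si](C)(C)C(C)(C)C)C[C@@](O)(C(C)C)[C@H]23)cc1OC | intermediate
28 | 2α,4β,10α-triol 6α-(3,4-dimethoxybenzoate) | COc1ccc(C(=O)O[C@H]2CC(C)=C[C@@H](O)[C@@]3(C)[C@@H](O)C[C@@](O)(C(C)C)[C@H]23)cc1OC | intermediate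
29 | CNP0320758.1 | COc1ccc(C(=O)O[C@H]2CC(C)=C[C@@H](OC(C)=O)[C@@]3(C)[C@@H](OC(C)=O)C[C@@](O)(C(C)C)[C@H]23)cc1OC | target

**Step count:** 21 steps in total; longest linear sequence 19 steps (steps 1–10 and 13–21); the diazo partner takes 2 steps (11–12).

**Steps most likely to fail**

Step 13 (key step, proposed new method). The carbenoid may be consumed by vinylogous attack at its silyloxy terminus, by silyl transfer or by dimerisation. The catalyst and the C2/C4 stereocentres may be mismatched, giving poor facial selectivity. The cyclopropane may form with the alkenyl groups trans, or the Z methyl group may stall the Cope step. The fallback builds the same divinylcyclopropane stepwise by known reaction types. It sets out from diene 13 and returns at 19.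
- Ethyl 2-diazopent-4-enoate F1 is made by deacylative Regitz diazo transfer from commercial ethyl 2-acetylpent-4-enoate (4-acetamidobenzenesulfonyl azide, DBU).
- F1 is added to 13 at −78 °C with Rh2(O2CCPh3)4, or with the chiral tert-leucinate Rh2(PTTL)4 for face control. This is the established low‑temperature cyclopropanation of enol ethers by α‑alkyl diazoesters, and it should give the allyl-substituted siloxycyclopropane ester F2.
- Lemieux–Johnson cleavage of the terminal alkene (OsO4 cat., NaIO4, 2,6-lutidine) gives the cyclopropylacetaldehyde F3.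
- Enol silylation (TBSCl, DBU, CH2Cl2) gives 18, from which the Z enol ether is removed, and 18 is heated in toluene to give 19.

Step 17 (C5 epimerisation). Enolisation toward C7 may move the C8=C9 double bond into conjugation or expel the C10 silyloxy group. Ring B may open by retro‑aldol cleavage, or the equilibrium may not favour the trans fusion. The fallback sets C5 by hydride delivery in place of protonation. It sets out from 22 and returns at 25.
- Mild acid (p-TsOH·H2O cat., wet CH2Cl2) is allowed to unmask the ketone and eliminate the C4 oxygen, giving the C4=C5 enone F4.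
- Luche reduction (NaBH4, CeCl3·7H2O, MeOH) from the convex β face gives the 6α-allylic alcohol F5.
- Dimethyldioxirane epoxidises the tetrasubstituted C4=C5 alkene on the β face, giving the epoxy alcohol F6.
- NaAlH2(OCH2CH2OMe)2 in THF opens the epoxide: the C6 alkoxyaluminate delivers hydride to C5 from the α face with inversion, and the C4 oxygen stays β, giving 25.

Step 12 (vinyldiazo ester). The dehydration may give E/Z mixtures, and the electron‑rich vinyldiazo ester may cyclise to a pyrazole or decompose on handling. The fallback makes the diazo partner by enol silylation and diazo transfer in place of aldol and dehydration. It sets out from diene 13 with commercial methyl 4-oxobutanoate (COC(=O)CCC=O) and returns at 20.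
- TBSOTf and Et3N convert the oxoester into methyl 4-(TBSO)but-3-enoate F7, from which the E isomer is separated.
- Regitz diazo transfer (4-acetamidobenzenesulfonyl azide, DBU, MeCN) gives methyl (E)-4-(TBSO)-2-diazobut-3-enoate F8.
- F8 replaces 17 in step 13 and gives the methyl ester analogue of the cycloadduct F9.
- i-Bu2AlH reduction of F9 gives 20.

**Further compounds**
F1 | step 13 | ethyl 2-diazopent-4-enoate | C=CCC(=[N+]=[N-])C(=O)OCC
F2 | step 13 | ethyl 1-allyl-2-(TESO)-2-(ring B cyclopentenyl)cyclopropane-1-carboxylate, allyl cis to cyclopentenyl | CCOC(=O)[C@]1(CC=C)C[C@@]1(O[Si](CC)(CC)CC)C2=C(C)[C@@H](O[Si](C)(C)C(C)(C)C)C[C@@]2(O[Si](CC)(CC)CC)C(C)C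
F3 | step 13 | ethyl 1-(2-oxoethyl)-2-(TESO)-2-(ring B cyclopentenyl)cyclopropane-1-carboxylate | CCOC(=O)[C@]1(CC=O)C[C@@]1(O[Si](CC)(CC)CC)C2=C(C)[C@@H](O[Si](C)(C)C(C)(C)C)C[C@@]2(O[Si](CC)(CC)CC)C(C)C
F4 | step 17 | 2α,10α-bis(TBSO)-1β,8-dimethyl-4-(propan-2-yl)bicyclo[5.3.0]deca-4,8-dien-6-one | O=C1CC(C)=C[C@@H](O[Si](C)(C)C(C)(C)C)[C@@]2(C)[C@@H](O[Si](C)(C)C(C)(C)C)CC(C(C)C)=C12
F5 | step 17 | 2α,10α-bis(TBSO)-1β,8-dimethyl-4-(propan-2-yl)bicyclo[5.3.0]deca-4,8-dien-6α-ol | O[C@H]1CC(C)=C[C@@H](O[Si](C)(C)C(C)(C)C)[C@@]2(C)[C@@H](O[Si](C)(C)C(C)(C)C)CC(C(C)C)=C12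
F6 | step 17 | 4β,5β-epoxide of F5 | O[C@H]1CC(C)=C[C@@H](O[Si](C)(C)C(C)(C)C)[C@@]2(C)[C@@H](O[Si](C)(C)C(C)(C)C)C[C@]3(C(C)C)O[C@]123
F7 | step 12 | methyl (E)-4-(TBSO)but-3-enoate | COC(=O)C/C=C/O[Si](C)(C)C(C)(C)C
F8 | step 12 | methyl (E)-4-(TBSO)-2-diazobut-3-enoate | COC(=O)C(=[N+]=[N-])/C=C/O[Si](C)(C)C(C)(C)C
F9 | step 12 | methyl ester analogue of 19 | CC[Si](CC)(CC)OC1=C2[C@](O[Si](CC)(CC)CC)(C(C)C)C[C@H](O[Si](C)(C)C(C)(C)C)[C@]2(C)[C@H](O[Si](C)(C)C(C)(C)C)C=C(C(=O)OC)C1
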